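**Remark (assumption):** the target has no stereogenic centre or axis and is achiral, so no enantiocontrol is needed. Intermediates 5, 15, 16 and 18 each carry one stereocentre, are racemic, and lose that centre later.

## Retrosynthetic overview

1. Feature: the benzo ring C4a–C5–C6–C7–C8–C8a of the 2H-chromene carries O1 on C8a, OMe on C8 and OH on C5 (para to C8). C4a, C5, C8 and C8a with their oxygens map onto the four carbons of squaric acid, and C6/C7 onto a vinyl group.
2. Target 23 ⇐ chromanol 19 by oxidation-level changes only: O-acetyl mask, ArC≡CAr to ArCO–COAr, C3–C4 dehydrogenation, unmasking.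
3. 19 ⇐ cyclobutenone 16: the benzene ring is formed by ring opening to a dienylketene and 6π closure (C5–C6 bond).
4. 16 ⇐ pyrano-fused cyclobutenedione 8 + (E)-iodoenyne 13 (alkenyllithium addition at C8, O-methylation); 8 ⇐ diisopropyl squarate 3 + silylated 4-bromo-2-methylbutan-2-ol; 13 ⇐ 4-ethynylanisole 9.
5. Ring order: cyclobutene (bought) → dihydropyran (step 3) → benzene (step 7); the anisyl ring is bought.

Key step: step 7

## Route

Step 1
Reactants: 1 4-bromo-2-methylbutan-2-ol
Product: 2 (4-bromo-2-methylbutan-2-yl)oxy-trimethylsilane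
Conditions: TMSCl, imidazole, CH2Cl2, 0 °C → rt
Reagents that add atoms: chlorotrimethylsilane, C[Si](C)(C)Cl
Why: O-silylation of the tertiary alcohol through the N-silylimidazolium species masks the hydroxyl so that the primary bromide can be turned into a Grignard reagent, and the group is chosen to fall off under the acid of step 3.

Step 2
Reactants: 2 (4-bromo-2-methylbutan-2-yl)oxy-trimethylsilane; 3 diisopropyl squarate
Product: 5 4-hydroxy-2,3-di(propan-2-yloxy)-4-[3-methyl-3-(trimethylsilyloxy)butyl]cyclobut-2-en-1-one (racemic), via Grignard reagent 4 (not isolated)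
Conditions: Mg, I2 (cat.), THF, rt → 40 °C; then 3, THF, −78 °C; aq. NH4Cl
Reagents that add atoms: none
Why: Grignard formation from the primary bromide and 1,2-addition to one of the two equivalent carbonyls of the squarate at −78 °C should stop at mono-addition because the resulting alkoxide deactivates the ring; the new carbinol centre is racemic and is removed in step 3.

Step 3
Reactants: 5 4-hydroxy-2,3-di(propan-2-yloxy)-4-[3-methyl-3-(trimethylsilyloxy)butyl]cyclobut-2-en-1-one
Product: 8 3,3-dimethyl-2-oxabicyclo[4.2.0]oct-1(6)-ene-7,8-dione, via silyloxybutyl semisquarate 6 (not isolated), via hydroxybutyl semisquarate 7 (not isolated)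
Conditions: 12 M HCl (0.3 equiv), CH2Cl2, rt; then TsOH·H2O (cat.), toluene, 40 °C, reduced pressure (removal of i-PrOH)
Reagents that add atoms: water, O
Why: Acid ionises the tertiary allylic hydroxyl, water is captured at the isopropoxy-stabilised terminus and isopropanol is lost (the standard squarate 1,3-carbonyl transposition to a 3-alkoxy-4-alkylcyclobutenedione), the same acid cleaves the labile silyl ether, and the freed tertiary hydroxyl then displaces the remaining isopropoxy group by conjugate addition–elimination (vinylogous transesterification, six-membered ring), driven by distilling off isopropanol.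

Step 4
Reactants: 9 1-ethynyl-4-methoxybenzene (4-ethynylanisole)
Product: 12 3-(4-methoxyphenyl)prop-2-ynal, via lithium acetylide 10 (not isolated), via lithium hemiaminal alkoxide 11 (not isolated)
Conditions: n-BuLi, THF, −78 → −40 °C; DMF; reverse quench into aq. KH2PO4/MTBE, 0 °C
Reagents that add atoms: N,N-dimethylformamide, CN(C)C=O
Why: Formylation of the lithium acetylide with DMF gives a stable hemiaminal alkoxide, and the buffered reverse quench should release the ynal without conjugate addition of dimethylamine.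

Step 5
Reactants: 12 3-(4-methoxyphenyl)prop-2-ynal
Product: 13 (E)-1-iodo-4-(4-methoxyphenyl)but-1-en-3-yne
Conditions: CrCl2 (6 equiv), CHI3 (2 equiv), THF–dioxane, 0 °C → rt
Reagents that add atoms: iodoform, IC(I)I
Why: Takai iodo-olefination through the geminal dichromium reagent should give mainly the (E)-iodoalkene by anti elimination of the β-oxidochromium adduct; any (Z) isomer is removed by chromatography and would in any case lead to the same arene, since the alkene geometry is erased in step 7.

Step 6
Reactants: 13 (E)-1-iodo-4-(4-methoxyphenyl)but-1-en-3-yne; 8 3,3-dimethyl-2-oxabicyclo[4.2.0]oct-1(6)-ene-7,8-dione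
Product: 16 8-methoxy-8-[(E)-4-(4-methoxyphenyl)but-1-en-3-yn-1-yl]-3,3-dimethyl-2-oxabicyclo[4.2.0]oct-1(6)-en-7-one (racemic), via enynyllithium 14 (not isolated), via lithium carbinolate 15 (not isolated)
Conditions: 13, t-BuLi (2.0 equiv), Et2O, −78 °C; cannulate into 8, THF, −78 °C; MeOTf, −78 → 0 °C
Reagents that add atoms: methyl trifluoromethanesulfonate, COS(=O)(=O)C(F)(F)F
Why: Iodine–lithium exchange proceeds with retention of alkene geometry, the alkenyllithium should add 1,2 to C8=O (the ketone next to the oxygen-bearing C1) and not to C7=O (deactivated as a vinylogous ester carbonyl), and the lithium alkoxide is O-methylated in situ; the new C8 centre is racemic and is destroyed in step 7.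

Step 7
Reactants: 16 8-methoxy-8-[(E)-4-(4-methoxyphenyl)but-1-en-3-yn-1-yl]-3,3-dimethyl-2-oxabicyclo[4.2.0]oct-1(6)-en-7-one
Product: 19 8-methoxy-6-[(4-methoxyphenyl)ethynyl]-2,2-dimethylchroman-5-ol, via dienylketene 17 (not isolated), via cyclohexadienone 18 (not isolated)
Conditions: degassed toluene (0.02 M), 110 °C, Ar, base-washed glassware
Reagents that add atoms: none
Why: Heating cleaves the C(=O)–C(OMe) bond of the four-membered ring by thermal conrotatory 4π-electrocyclic opening to dienylketene 17, in which the future C4a–C8a bond is held in the dihydropyran ring so that the ketene and the exocyclic enol-ether diene are fixed s-cis. The ketene carbon (future C5) then closes onto the alkene terminus carrying the arylethynyl group (future C6) by thermal disrotatory 6π-electrocyclisation, forming the six-membered carbocycle as cyclohexa-2,4-dienone 18, which enolises to phenol 19. The closest known reaction type is the thermal ring expansion of squarate-derived 4-alkenyl-4-alkoxycyclobutenones to mono-protected hydroquinones. No stereocentre is created that persists: C8 of 16 becomes aromatic C8 and the transient C6 centre of 18 is erased on tautomerisation. The selectivity the step needs is torquoselectivity in the ring opening (alkenyl inward, methoxy outward), which the donor methoxy group on the carbinol carbon secures through its preference for outward rotation. Strain release and aromatisation make the sequence irreversible, and neutral, dilute, oxygen-free conditions should keep the o-alkynylphenol from closing to a benzofuran or being oxidised.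

Step 8
Reactants: 19 8-methoxy-6-[(4-methoxyphenyl)ethynyl]-2,2-dimethylchroman-5-ol
Product: 20 8-methoxy-6-[(4-methoxyphenyl)ethynyl]-2,2-dimethylchroman-5-yl acetate
Conditions: Ac2O, pyridine, DMAP (cat.), CH2Cl2, 0 °C → rt
Reagents that add atoms: acetic anhydride, CC(=O)OC(C)=O
Why: DMAP-catalysed O-acylation masks the p-methoxyphenol, which would otherwise be oxidised to a quinone by permanganate or DDQ and could add 5-endo to the neighbouring alkyne.

Step 9
Reactants: 20 8-methoxy-6-[(4-methoxyphenyl)ethynyl]-2,2-dimethylchroman-5-yl acetate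
Product: 21 8-methoxy-6-[(4-methoxyphenyl)(oxo)acetyl]-2,2-dimethylchroman-5-yl acetate
Conditions: KMnO4, NaHCO3, MgSO4, acetone–H2O, 0 °C → rt; NaHSO3 work-up
Reagents that add atoms: potassium permanganate, [K+].[O-][Mn](=O)(=O)=O
Why: Buffered permanganate oxidation of a diarylalkyne to the benzil through a cyclic manganate ester involves no electrophilic activation of the alkyne, so the ortho acetoxy group should not be drawn into benzofuran formation (the reason I2/DMSO or Pd(II) is avoided), and the chroman CH2 groups, the ethers and the acetate should survive at neutral pH.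

Step 10
Reactants: 21 8-methoxy-6-[(4-methoxyphenyl)(oxo)acetyl]-2,2-dimethylchroman-5-yl acetate
Product: 22 8-methoxy-6-[(4-methoxyphenyl)(oxo)acetyl]-2,2-dimethyl-2H-chromen-5-yl acetate
Conditions: DDQ (2 equiv), 1,4-dioxane, reflux
Reagents that add atoms: none
Why: DDQ dehydrogenation by hydride abstraction from benzylic C4 (cation stabilised by O1 through C8a) and loss of H-3 gives the 2H-chromene, a known conversion for acyl-substituted 2,2-dimethylchromans; the C6 acyl group is meta to C4a and the gem-dimethyl group blocks further oxidation.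

Step 11
Reactants: 22 8-methoxy-6-[(4-methoxyphenyl)(oxo)acetyl]-2,2-dimethyl-2H-chromen-5-yl acetate
Product: 23 dielsianone, 1-(5-hydroxy-8-methoxy-2,2-dimethyl-2H-chromen-6-yl)-2-(4-methoxyphenyl)ethane-1,2-dione
Conditions: K2CO3 (0.2 equiv), MeOH, 0 °C; pH 5 buffer
Reagents that add atoms: none
Why: Methanolysis of an aryl acetate activated by the ortho acyl group is fast under mild carbonate catalysis, the 1,2-diketone has no α-hydrogen to enolise, and the freed phenol is stabilised by hydrogen bonding to the C6 carbonyl.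

## Compound list

1 | 4-bromo-2-methylbutan-2-ol | CC(C)(O)CCBr | starting material
2 | (4-bromo-2-methylbutan-2-yl)oxy-trimethylsilane | C[Si](C)(C)OC(C)(C)CCBr | intermediate
3 | diisopropyl squarate | CC(C)OC1=C(OC(C)C)C(=O)C1=O | starting material
4 | [3-methyl-3-(trimethylsilyloxy)butyl]magnesium bromide | C[Si](C)(C)OC(C)(C)CC[Mg]Br | intermediate
5 | 4-hydroxy-2,3-di(propan-2-yloxy)-4-[3-methyl-3-(trimethylsilyloxy)butyl]cyclobut-2-en-1-one (racemic) | CC(C)OC1=C(OC(C)C)C(O)(CCC(C)(C)O[Si](C)(C)C)C1=O | intermediate
6 | 3-[3-methyl-3-(trimethylsilyloxy)butyl]-4-(propan-2-yloxy)cyclobut-3-ene-1,2-dione | CC(C)OC1=C(CCC(C)(C)O[Si](C)(C)C)C(=O)C1=O | intermediate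
7 | 3-(3-hydroxy-3-methylbutyl)-4-(propan-2-yloxy)cyclobut-3-ene-1,2-dione | CC(C)OC1=C(CCC(C)(C)O)C(=O)C1=O | intermediate
8 | 3,3-dimethyl-2-oxabicyclo[4.2.0]oct-1(6)-ene-7,8-dione | CC1(C)CCC2=C(O1)C(=O)C2=O | intermediate
9 | 1-ethynyl-4-methoxybenzene (4-ethynylanisole) | COc1ccc(C#C)cc1 | starting material
10 | lithium (4-methoxyphenyl)acetylide | COc1ccc(C#C[Li])cc1 | intermediate
11 | lithium 1-(dimethylamino)-3-(4-methoxyphenyl)prop-2-yn-1-olate (racemic) | COc1ccc(C#CC(O[Li])N(C)C)cc1 | intermediate
12 | 3-(4-methoxyphenyl)prop-2-ynal | COc1ccc(C#CC=O)cc1 | intermediate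
13 | (E)-1-iodo-4-(4-methoxyphenyl)but-1-en-3-yne | COc1ccc(C#C/C=C/I)cc1 | intermediate
14 | (E)-[4-(4-methoxyphenyl)but-1-en-3-yn-1-yl]lithium | COc1ccc(C#C/C=C/[Li])cc1 | intermediate
15 | lithium alkoxide of 8-hydroxy-8-[(E)-4-(4-methoxyphenyl)but-1-en-3-yn-1-yl]-3,3-dimethyl-2-oxabicyclo[4.2.0]oct-1(6)-en-7-one (racemic) | COc1ccc(C#C/C=C/C2(O[Li])C(=O)C3=C2OC(C)(C)CC3)cc1 | intermediate
16 | 8-methoxy-8-[(E)-4-(4-methoxyphenyl)but-1-en-3-yn-1-yl]-3,3-dimethyl-2-oxabicyclo[4.2.0]oct-1(6)-en-7-one (racemic) | COc1ccc(C#C/C=C/C2(OC)C(=O)C3=C2OC(C)(C)CC3)cc1 | intermediate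
17 | dienylketene: 2-[(1Z,3E)-1-methoxy-5-(4-methoxyphenyl)pent-1,3-dien-4-yn-1-ylidene... ] i.e. 3-(oxomethylidene)-2-[(E)-1-methoxy-5-(4-methoxyphenyl)pent-2-en-4-yn-1-ylidene]-6,6-dimethyloxane, methoxy cis to the ring oxygen | O=C=C1CCC(C)(C)O/C1=C(\OC)/C=C/C#Cc1ccc(OC)cc1 | intermediate
18 | 8-methoxy-6-[(4-methoxyphenyl)ethynyl]-2,2-dimethyl-3,4-dihydro-2H-chromen-5(6H)-one (racemic) | COC1=CC(C#Cc2ccc(OC)cc2)C(=O)C2=C1OC(C)(C)CC2 | intermediate
19 | 8-methoxy-6-[(4-methoxyphenyl)ethynyl]-2,2-dimethylchroman-5-ol | COc1ccc(C#Cc2cc(OC)c3c(c2O)CCC(C)(C)O3)cc1 | intermediate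
20 | 8-methoxy-6-[(4-methoxyphenyl)ethynyl]-2,2-dimethylchroman-5-yl acetate | COc1ccc(C#Cc2cc(OC)c3c(c2OC(C)=O)CCC(C)(C)O3)cc1 | intermediate
21 | 8-methoxy-6-[(4-methoxyphenyl)(oxo)acetyl]-2,2-dimethylchroman-5-yl acetate | COc1ccc(C(=O)C(=O)c2cc(OC)c3c(c2OC(C)=O)CCC(C)(C)O3)cc1 | intermediate
22 | 8-methoxy-6-[(4-methoxyphenyl)(oxo)acetyl]-2,2-dimethyl-2H-chromen-5-yl acetate | COc1ccc(C(=O)C(=O)c2cc(OC)c3c(c2OC(C)=O)C=CC(C)(C)O3)cc1 | intermediate
23 | dielsianone, 1-(5-hydroxy-8-methoxy-2,2-dimethyl-2H-chromen-6-yl)-2-(4-methoxyphenyl)ethane-1,2-dione | COc1ccc(C(=O)C(=O)c2cc(OC)c3c(c2O)C=CC(C)(C)O3)cc1 | target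

## Step count and risks

Total steps: 11. Longest linear sequence: 9 (steps 1, 2, 3, 6, 7, 8, 9, 10, 11).

**Step 7.** The electrocyclic cascade may be undercut by thermal 5-endo closure of the freed phenol onto the alkyne, or by oligomerisation of the conjugated enyne at the ketene stage. The fallback keeps the ring expansion but brings in the arylethynyl group afterwards by cross-coupling. It sets out from 8. Vinylmagnesium bromide (THF, −78 °C) should add at C8 to give 8-ethenyl-8-hydroxy-3,3-dimethyl-2-oxabicyclo[4.2.0]oct-1(6)-en-7-one F2. Methylation with MeI/Ag2O gives 8-ethenyl-8-methoxy-3,3-dimethyl-2-oxabicyclo[4.2.0]oct-1(6)-en-7-one F3. Thermolysis in toluene at 110 °C gives 8-methoxy-2,2-dimethylchroman-5-ol F4. NIS in MeCN at 0 °C should iodinate C6, which is ortho to the hydroxyl and para to O1, giving 6-iodo-8-methoxy-2,2-dimethylchroman-5-ol F5. Acetylation gives 6-iodo-8-methoxy-2,2-dimethylchroman-5-yl acetate F6. Sonogashira coupling of F6 with 9 (PdCl2(PPh3)2, CuI, Et3N, rt) returns to the route at 20.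

**Step 3.** Dehydration or chloride substitution at the tertiary carbinol may outpace its addition to the vinylogous ester. The fallback forms the O–CMe2 bond instead of the O–C(sp2) bond. It sets out from 7, isolated after the HCl treatment together with any alkene or chloride derived from it, all of which feed the same tertiary cation. Hydrolysis of the isopropyl vinylogous ester (6 M HCl, THF, 50 °C) gives 3-hydroxy-4-(3-hydroxy-3-methylbutyl)cyclobut-3-ene-1,2-dione F1. Strong acid (TfOH cat., CH2Cl2, 0 °C) should then alkylate the vinylogous acid through the tertiary cation, in the manner of hydroxyquinone-to-pyran cyclisations. Both oxygens flanking the chain-bearing carbon are equivalent, so either closure returns to the route at 8.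

**Step 10.** Hydride abstraction from C4 of the acyl- and acetoxy-substituted chroman may be slow, so that decomposition under prolonged heating competes. The fallback sets out from 21. Radical bromination (NBS, AIBN, PhCF3, 80 °C) should give 4-bromo-8-methoxy-6-[(4-methoxyphenyl)(oxo)acetyl]-2,2-dimethylchroman-5-yl acetate F7. Elimination with DBU (toluene, rt) returns to the route at 22.

## Further compounds

F1 | step 3 | 3-hydroxy-4-(3-hydroxy-3-methylbutyl)cyclobut-3-ene-1,2-dione | CC(C)(O)CCC1=C(O)C(=O)C1=O
F2 | step 7 | 8-ethenyl-8-hydroxy-3,3-dimethyl-2-oxabicyclo[4.2.0]oct-1(6)-en-7-one (racemic) | C=CC1(O)C(=O)C2=C1OC(C)(C)CC2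
F3 | step 7 | 8-ethenyl-8-methoxy-3,3-dimethyl-2-oxabicyclo[4.2.0]oct-1(6)-en-7-one (racemic) | C=CC1(OC)C(=O)C2=C1OC(C)(C)CC2
F4 | step 7 | 8-methoxy-2,2-dimethylchroman-5-ol | COc1ccc(O)c2c1OC(C)(C)CC2
F5 | step 7 | 6-iodo-8-methoxy-2,2-dimethylchroman-5-ol | COc1cc(I)c(O)c2c1OC(C)(C)CC2
F6 | step 7 | 6-iodo-8-methoxy-2,2-dimethylchroman-5-yl acetate | COc1cc(I)c(OC(C)=O)c2c1OC(C)(C)CC2
F7 | step 10 | 4-bromo-8-methoxy-6-[(4-methoxyphenyl)(oxo)acetyl]-2,2-dimethylchroman-5-yl acetate (racemic) | COc1ccc(C(=O)C(=O)c2cc(OC)c3c(c2OC(C)=O)C(Br)CC(C)(C)O3)cc1
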